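The ring is numbered as in the target (C1 carbonyl, C2=C3, C4 and C5 carbinols, C6 methylene) and is cut at C2–C3 and C4–C5. The 1,3-relation of the C1 ketone and the C5 tertiary carbinol (C1–C6–C5) is stored in a 3-benzyloxy-3-alkylcyclobutanone in which C2 is still bonded to C5. Silylium-triggered opening of this strained donor–acceptor ring gives a C2 enol ether/C5 oxocarbenium pair. The silyl enol ether of benzyloxyacetaldehyde (C3–C4) is inserted, C4 adding to C5 and C2 closing on C3, and silanol loss gives the enone. One operation thus joins the two oxygen-bearing carbons C4 and C5 and creates C2=C3, with a chiral disulfonimide counteranion setting both stereocentres.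

Key step: step 8

The sense of induction in step 8 is not assigned in advance; both enantiomers of the disulfonimide are equally accessible, and the route is written for the one that leads to the (4S,5S) series.

Step 1
Reactants: 1 16-bromohexadecanoic acid; 2 but-1-yne
Product: 3 icos-17-ynoic acid
Conditions: 2 (3.2 equiv), n-BuLi (3.0 equiv), THF–DMPU, −78 to 25 °C; then aq. HCl
Reagents that add atoms: none
Why: Acetylide alkylation (SN2) of lithium but-1-ynide by the primary bromide, the acid being carried through as its lithium carboxylate.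

Step 2
Reactants: 3 icos-17-ynoic acid
Product: 4 (17E)-icos-17-enoic acid
Conditions: Na, NH3 (l)–THF, −33 °C; then NH4Cl
Reagents that add atoms: none
Why: Dissolving-metal reduction of the internal alkyne runs through the trans vinyl radical/anion and should set the (E)-alkene, the carboxylate being inert.

Step 3
Reactants: 4 (17E)-icos-17-enoic acid
Product: 5 benzyl (17E)-icos-17-enoate
Conditions: BnBr, K2CO3, DMF, 25 °C
Reagents that add atoms: benzyl bromide, BrCc1ccccc1
Why: SN2 O-alkylation of the potassium carboxylate gives the benzyl ester, whose benzyl group later serves as the protecting group of the C5 oxygen.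

Step 4
Reactants: 5 benzyl (17E)-icos-17-enoate
Product: 6 (18E)-2-(benzyloxy)henicosa-1,18-diene
Conditions: Cp2TiMe2 (3 equiv), toluene, 65 °C, dark
Reagents that add atoms: bis(cyclopentadienyl)dimethyltitanium, C[Ti](C)(C1C=CC=C1)C1C=CC=C1
Why: Petasis methylenation (titanocene methylidene, [2+2]/retro-[2+2]) should turn the ester carbonyl into the 1,1-disubstituted benzyl enol ether without touching the isolated alkene.

Step 5
Reactants: 6 (18E)-2-(benzyloxy)henicosa-1,18-diene
Product: 7 3-(benzyloxy)-2,2-dichloro-3-[(16E)-nonadec-16-en-1-yl]cyclobutan-1-one (racemate)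
Conditions: Cl2CHCOCl (1.5 equiv), Et3N (1.6 equiv), hexane, 0 to 25 °C, slow addition
Reagents that add atoms: dichloroacetyl chloride, ClC(Cl)C(Cl)=O (source of dichloroketene, ClC(Cl)=C=O)
Why: Ketene–alkene [2+2] cycloaddition in which the nucleophilic CH2 terminus of the enol ether bonds to the ketene carbonyl carbon, placing the benzyloxy-bearing carbon at C3; the electron-rich enol ether should react far faster than the isolated (E)-alkene, and the new stereocentre (racemic) disappears in step 6.

Step 6
Reactants: 7 3-(benzyloxy)-2,2-dichloro-3-[(16E)-nonadec-16-en-1-yl]cyclobutan-1-one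
Product: 8 3-(benzyloxy)-3-[(16E)-nonadec-16-en-1-yl]cyclobutan-1-one
Conditions: Zn dust, NH4Cl, MeOH, 25 °C
Reagents that add atoms: none
Why: Zinc-mediated reductive dechlorination of the α,α-dichloroketone under buffered protic conditions should give the achiral donor–acceptor cyclobutanone.

Step 7
Reactants: 9 (benzyloxy)acetaldehyde
Product: 10 (Z)-2-(benzyloxy)-1-(trimethylsilyloxy)ethene
Conditions: Me3SiCl, Et3N, MeCN, 25 °C
Reagents that add atoms: chlorotrimethylsilane, C[Si](C)(C)Cl
Why: Silyl enol ether formation under amine base should give mainly the Z isomer, as is usual for α-alkoxy aldehydes.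

Step 8
Reactants: 8 3-(benzyloxy)-3-[(16E)-nonadec-16-en-1-yl]cyclobutan-1-one; 10 (Z)-2-(benzyloxy)-1-(trimethylsilyloxy)ethene
Product: 12 (4S,5S)-4,5-bis(benzyloxy)-5-[(16E)-nonadec-16-en-1-yl]cyclohex-2-en-1-one, via silyloxy ketone 11 (not isolated)
Conditions: 10 (1.5 equiv), 3,3′-bis[3,5-bis(trifluoromethyl)phenyl]-1,1′-binaphthalene-2,2′-disulfonimide (5 mol %, the enantiomer that gives the (4S,5S)-enone), toluene, −78 °C; then DBU (3 equiv), −78 to 0 °C, same flask
Reagents that add atoms: none
Why: Proposed new method: the disulfonimide is silylated by 10 and the resulting silylium ion pair silylates the carbonyl oxygen of 8, so that ring strain and the benzyloxy donor drive heterolysis of one of the two equivalent C2–C5 bonds to a silyl enol ether (C1=C2) and an O-benzyl oxocarbenium ion at C5 paired with the chiral anion; C4 of 10 adds to C5, the silyloxycarbenium ion formed at C3 is trapped by C2 with release of the silylium ion, and DBU then expels trimethylsilanolate from C3 of 11 (E1cB) to give the C2=C3 enone. The closest known reaction types are the racemic EtAlCl2-promoted formal [4+2] cycloaddition of 3-alkoxycyclobutanones with silyl enol ethers and disulfonimide-catalysed enantioselective Mukaiyama aldol additions. The six-membered ring closes by a 6-(enolendo)-exo-trig Mukaiyama aldol step. C5 and C4 are both set in the addition to the oxocarbenium ion: the binaphthyl anion of the contact ion pair screens one face of C5 (it has to tell the n-alkyl chain from the bulkier silyloxyallyl arm), and in the open antiperiplanar transition state the benzyloxy group on C4 turns away from that bulkier arm, which should give the 4,5-trans arrangement. The step needs attack by the benzyloxy-bearing carbon of 10 (secured by the silyloxy donor on the neighbouring carbon, as in Mukaiyama aldol reactions of this enolsilane) and loss of the C3 silyloxy group in preference to the C5 benzyloxy group (secured by the better nucleofuge at a secondary carbon); the mirror symmetry of 8 makes it irrelevant for the constitution which of the two C–C bonds breaks.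

Step 9
Reactants: 12 (4S,5S)-4,5-bis(benzyloxy)-5-[(16E)-nonadec-16-en-1-yl]cyclohex-2-en-1-one
Product: 13 (4S,5S)-4,5-dihydroxy-5-[(16E)-nonadec-16-en-1-yl]cyclohex-2-en-1-one
Conditions: BCl3 (4 equiv), C6HMe5 (6 equiv), CH2Cl2, −78 °C; then MeOH, aq. NaHCO3
Reagents that add atoms: none
Why: Lewis-acid cleavage of both benzyl ethers at the benzylic C–O bonds (the ring C–O bonds stay intact, so C4 and C5 keep their configuration), the benzyl cations being removed by Friedel–Crafts capture with pentamethylbenzene.

Compound list
1 | 16-bromohexadecanoic acid | OC(=O)CCCCCCCCCCCCCCCBr | starting material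
2 | but-1-yne | C#CCC | starting material
3 | icos-17-ynoic acid | OC(=O)CCCCCCCCCCCCCCCC#CCC | intermediate
4 | (17E)-icos-17-enoic acid | OC(=O)CCCCCCCCCCCCCCC/C=C/CC | intermediate
5 | benzyl (17E)-icos-17-enoate | O=C(OCc1ccccc1)CCCCCCCCCCCCCCC/C=C/CC | intermediate
6 | (18E)-2-(benzyloxy)henicosa-1,18-diene | C=C(OCc1ccccc1)CCCCCCCCCCCCCCC/C=C/CC | intermediate
7 | 3-(benzyloxy)-2,2-dichloro-3-[(16E)-nonadec-16-en-1-yl]cyclobutan-1-one (racemate, ring stereocentre left open) | O=C1CC(OCc2ccccc2)(CCCCCCCCCCCCCCC/C=C/CC)C1(Cl)Cl | intermediate
8 | 3-(benzyloxy)-3-[(16E)-nonadec-16-en-1-yl]cyclobutan-1-one | O=C1CC(OCc2ccccc2)(CCCCCCCCCCCCCCC/C=C/CC)C1 | intermediate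
9 | (benzyloxy)acetaldehyde | O=CCOCc1ccccc1 | starting material
10 | (Z)-2-(benzyloxy)-1-(trimethylsilyloxy)ethene | C[Si](C)(C)O/C=C\OCc1ccccc1 | intermediate
11 | (4S,5S)-4,5-bis(benzyloxy)-5-[(16E)-nonadec-16-en-1-yl]-3-(trimethylsilyloxy)cyclohexan-1-one (C3 left open, lost on elimination) | CC/C=C/CCCCCCCCCCCCCCC[C@]1(OCc2ccccc2)CC(=O)CC(O[Si](C)(C)C)[C@@H]1OCc1ccccc1 | intermediate (not isolated)
12 | (4S,5S)-4,5-bis(benzyloxy)-5-[(16E)-nonadec-16-en-1-yl]cyclohex-2-en-1-one | CC/C=C/CCCCCCCCCCCCCCC[C@]1(OCc2ccccc2)CC(=O)C=C[C@@H]1OCc1ccccc1 | intermediate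
13 | (4S,5S)-4,5-dihydroxy-5-[(16E)-nonadec-16-en-1-yl]cyclohex-2-en-1-one | CC/C=C/CCCCCCCCCCCCCCC[C@]1(O)CC(=O)C=C[C@@H]1O | target

Total step count: 9. Longest linear sequence: 8 steps (steps 1 to 6, 8 and 9).

Steps most likely to fail

Step 8 (proposed new method). Facial discrimination at the ketone-derived oxocarbenium ion may be poor, giving low enantioselectivity or a cis/trans mixture. Proton loss from the ring-opened ion, or 1,2-addition to the activated carbonyl, may also outrun the wanted C–C bond formation. The fallback uses known chemistry, sets out from 5 and rejoins the route at 13.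
- Half-reduction of 5 (i-Bu2AlH, CH2Cl2, −78 °C) should give (17E)-icos-17-enal F1.
- Asymmetric alkoxyallylboration of F1 should give (3S,4S,20E)-3-(methoxymethoxy)tricosa-1,20-dien-4-ol F2. The (Z)-3-(methoxymethoxy)allyl-diisopinocampheylborane is prepared from allyl methoxymethyl ether, s-BuLi, (+)-B-methoxydiisopinocampheylborane and BF3·OEt2; the closed chair transition state of the Z reagent gives the syn product.
- Dess–Martin oxidation should give (3S,20E)-3-(methoxymethoxy)tricosa-1,20-dien-4-one F3.
- Chelation-controlled Mukaiyama aldol addition of 2-(trimethylsilyloxy)buta-1,3-diene (TiCl4, CH2Cl2, −78 °C) should give (5S,6S)-5-hydroxy-6-(methoxymethoxy)-5-[(16E)-nonadec-16-en-1-yl]octa-1,7-dien-3-one F4. The nucleophile enters the titanium chelate of the ketone and ether oxygens from the face next to the hydrogen of the ether-bearing carbon.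
- Ring-closing metathesis (second-generation Grubbs catalyst, CH2Cl2, 40 °C) should give (4S,5S)-5-hydroxy-4-(methoxymethoxy)-5-[(16E)-nonadec-16-en-1-yl]cyclohex-2-en-1-one F5.
- Acetal cleavage (aq. HCl, THF, 25 °C) should give 13.

Step 6. The zinc enolate formed after loss of the first chloride may expel the β-benzyloxy group (cyclobutenone formation or ring opening) instead of being protonated. The fallback runs from 6 to 8: a [2+2] cycloaddition of 6 with unsubstituted ketene, generated in the flask from acetyl chloride and Et3N (MeCN, 60 °C, slow addition). This should deliver 8 directly, with no reductive step and no enolate, and it needs no compound outside the list (none, F0).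

Step 9. Lewis-acid-induced ionisation or β-elimination of the tertiary C5 oxygen, followed by aromatisation, may compete with benzylic C–O cleavage. The fallback runs from 12 to 13: oxidative debenzylation with DDQ in wet CH2Cl2 under green light (525 nm). It removes both benzyl groups as benzaldehyde by benzylic hydride abstraction under neutral conditions and needs no compound outside the list (none, F0).

Further compounds
F1 | step 8 | (17E)-icos-17-enal | O=CCCCCCCCCCCCCCCC/C=C/CC
F2 | step 8 | (3S,4S,20E)-3-(methoxymethoxy)tricosa-1,20-dien-4-ol | C=C[C@H](OCOC)[C@@H](O)CCCCCCCCCCCCCCC/C=C/CC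
F3 | step 8 | (3S,20E)-3-(methoxymethoxy)tricosa-1,20-dien-4-one | C=C[C@H](OCOC)C(=O)CCCCCCCCCCCCCCC/C=C/CC
F4 | step 8 | (5S,6S)-5-hydroxy-6-(methoxymethoxy)-5-[(16E)-nonadec-16-en-1-yl]octa-1,7-dien-3-one | CC/C=C/CCCCCCCCCCCCCCC[C@](O)(CC(=O)C=C)[C@@H](OCOC)C=C
F5 | step 8 | (4S,5S)-5-hydroxy-4-(methoxymethoxy)-5-[(16E)-nonadec-16-en-1-yl]cyclohex-2-en-1-one | CC/C=C/CCCCCCCCCCCCCCC[C@]1(O)CC(=O)C=C[C@@H]1OCOC
F0 | step 6 | none | none
F0 | step 9 | none | none
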